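A direct plan would build ring C first and ring A last: a Ti(OiPr)4/(S)-BINOL-catalysed Mukaiyama aldol would set C2 at the outset in the bis(methylthio)enone silyl ether A1, a keto-lactone A2 would be silylated to the Chan-type diene A3, and a single flask would close A1 to the thio-pyranone A4, join A4 to A3 and aromatise ring A by a vinylogous Dieckmann condensation.
Its weakest points would be: (a) that final cascade, three unprecedented events run at once on both advanced fragments, which would leave the ring A closure to chance in the step one would least like to risk on late material;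
(b) the carriage of C2, made first, through a Lewis acid beside a benzylic silyl ether and then through Et3N/MeOH, where β-alkoxy ketones and the product flavanone open by E1cB, which would leave the stereocentre to chance;
(c) the acid-catalysed hydroxybenzylation (large excess of a deactivated arene, product more nucleophilic than substrate) that opens a four-step run to A3, many steps for a fragment that brings only two benzyl groups.

**Plan of the new route**
Cuts: C2–aryl first (ring B becomes phenylboronic acid), then C8–CH2 (an o-quinone methide precursor), then O1–C2 and C2–C3 of ring C (one carbon from an amide acetal), C4–C4a (acetylation) and C6–CH2–aryl (Grignard addition to a ring A aldehyde).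
Ring A is bought, ring C grows on it as a flat chromone, and C2 is saturated only in the last step; ring A is never made de novo.
Feature used: C2, the only stereocentre, is the β-carbon of the vinylogous ester O1–C2=C3–C4=O of a chromone and carries an unsubstituted phenyl; ring A has a local twofold axis through C6 and C8a (C5–OH and C7–OH alike), so a 4-benzyl-3,5-dimethoxyphenol has two equivalent ortho carbons, gives one chromone and leaves C8 as the only free position.
Hence no cascade on late material, no regiochemical choice on ring A, all harsh reagents (BF3·OEt2, BBr3, ZnCl2) on achiral compounds, and a stereocentre that meets no reagent after it is formed.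
Key step: step 8

Assumption: the (R)-enantiomer of t-BuPyOx is taken to deliver phenyl to the C2 face that gives (2S), the mirror image of the sense established for the (S)-ligand with cyclic enones and chromones; should the sense be opposite, the (S)-ligand would be used.

Step 1
Reactants: 1 4-hydroxy-2,6-dimethoxybenzaldehyde; 2 2-methoxyphenylmagnesium bromide
Product: 4 4-(2-methoxybenzyl)-3,5-dimethoxyphenol, via diarylmethanol 3 (not isolated)
Conditions: 2 (3.2 equiv), THF, 0 → 40 °C; aq. NH4Cl; crude 3, Et3SiH (3 equiv), CF3CO2H (5 equiv), CH2Cl2, 0 °C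
Reagents that add atoms: none
Why: Grignard addition to the aldehyde (one equivalent of 2 is spent on the phenol, whose magnesium phenoxide only slows the addition) followed by ionic hydrogenation, in which the carbinol ionises to a cation stabilised by three ortho/para oxygens and takes hydride from Et3SiH; the racemic carbinol centre of 3 disappears, and the aldehyde carbon, para to the free OH and flanked by the two OMe groups, fixes the arm at what becomes C6.

Step 2
Reactants: 4 4-(2-methoxybenzyl)-3,5-dimethoxyphenol
Product: 6 1-[6-hydroxy-2,4-dimethoxy-3-(2-methoxybenzyl)phenyl]ethanone, via difluoroboron chelate 5 (not isolated)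
Conditions: Ac2O (1.5 equiv), BF3·OEt2 (3 equiv), ClCH2CH2Cl, 60 °C; then NaOAc, MeOH–H2O, 60 °C
Reagents that add atoms: acetic anhydride, CC(=O)OC(C)=O
Why: Friedel–Crafts (Fries-type) acetylation ortho to the free phenol, driven by formation of the difluoroboron chelate 5, which also stops a second acylation; the two ortho carbons of 4 are equivalent by the mirror plane through C1 and C4, so only one acetophenone can form and the last free ring carbon becomes C8.

Step 3
Reactants: 6 1-[6-hydroxy-2,4-dimethoxy-3-(2-methoxybenzyl)phenyl]ethanone
Product: 8 5,7-dimethoxy-6-(2-methoxybenzyl)-4H-chromen-4-one, via enaminone 7 (not isolated)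
Conditions: Me2NCH(OMe)2 (3 equiv), toluene, 95 °C; evaporation; 2 M HCl, CH2Cl2, 40 °C
Reagents that add atoms: N,N-dimethylformamide dimethyl acetal, COC(OC)N(C)C
Why: Chromone synthesis through an enaminone, in which the acetyl CH3 condenses with the amide acetal and the only free phenol then closes ring C by 6-endo addition to the β-carbon and loss of dimethylamine, so that O1 is necessarily the oxygen para to the benzyl arm.

Step 4
Reactants: 8 5,7-dimethoxy-6-(2-methoxybenzyl)-4H-chromen-4-one
Product: 9 5,7-dihydroxy-6-(2-hydroxybenzyl)-4H-chromen-4-one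
Conditions: BBr3 (8 equiv), CH2Cl2, −78 → 25 °C; ice-water
Reagents that add atoms: none
Why: BBr3 cleavage of the three aryl methyl ethers (the C5 ether assisted by chelation to C4=O), placed here because the chromone is achiral and stable to strong Lewis acid, whereas a flavanone could open and racemise.

Step 5
Reactants: 10 phenol; 11 methyl 5-formyl-2-hydroxybenzoate; 12 phenylboronic acid
Product: 14 methyl 2-hydroxy-5-(2-hydroxybenzyl)benzoate, via benzodioxaborin 13 (not isolated)
Conditions: 10 (3 equiv), 12 (1.1 equiv), EtCO2H (0.2 equiv), toluene, reflux, Dean–Stark; evaporation; Et3SiH (3 equiv), CF3CO2H, CH2Cl2, 0 → 25 °C; aq. work-up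
Reagents that add atoms: none
Why: Boron-templated ortho-hydroxyalkylation of phenol (the aryl phenylboronate binds the aldehyde and delivers it only to the ortho carbon, giving the 2-phenyl-4H-1,3,2-benzodioxaborin 13) followed by ionic hydrogenation of its doubly benzylic C–O bond with Et3SiH; the electron-poor salicylate ring cannot act as the nucleophile, so the 2,4'-linked diarylmethane should form without a para isomer, and the racemic centre of 13 is removed.

Step 6
Reactants: 14 methyl 2-hydroxy-5-(2-hydroxybenzyl)benzoate
Product: 15 4-(2-hydroxybenzyl)-2-(hydroxymethyl)phenol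
Conditions: LiAlH4 (3 equiv), THF, 0 → 25 °C; aq. potassium sodium tartrate
Reagents that add atoms: none
Why: Hydride reduction of the salicylate ester to the salicyl alcohol (an o-quinone methide precursor) with LiAlH4; the diarylmethane and both phenols, carried as aluminium phenoxides, are inert and the neutral tartrate work-up avoids premature ionisation.

Step 7
Reactants: 9 5,7-dihydroxy-6-(2-hydroxybenzyl)-4H-chromen-4-one; 15 4-(2-hydroxybenzyl)-2-(hydroxymethyl)phenol
Product: 16 5,7-dihydroxy-6-(2-hydroxybenzyl)-8-[2-hydroxy-5-(2-hydroxybenzyl)benzyl]-4H-chromen-4-one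
Conditions: ZnCl2 (2 equiv), 1,4-dioxane, 85 °C, 15 (1.1 equiv) added over 4 h
Reagents that add atoms: none
Why: ZnCl2-mediated ortho-hydroxybenzylation, in which the zinc-bound o-quinone methide (2-hydroxybenzyl cation) from 15 is captured in a Friedel–Crafts-type conjugate addition by C8, the only unsubstituted carbon of the phloroglucinol-type ring A and far more nucleophilic than any monophenol ring present, while slow addition keeps 15 from condensing with itself; no stereocentre is formed.

Step 8
Reactants: 16 5,7-dihydroxy-6-(2-hydroxybenzyl)-8-[2-hydroxy-5-(2-hydroxybenzyl)benzyl]-4H-chromen-4-one; 12 phenylboronic acid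
Product: 17 isouvarinol, (2S)-5,7-dihydroxy-6-(2-hydroxybenzyl)-8-[2-hydroxy-5-(2-hydroxybenzyl)benzyl]-2-phenylchroman-4-one
Conditions: Pd(OCOCF3)2 (10 mol%), (R)-4-tert-butyl-2-(pyridin-2-yl)-4,5-dihydrooxazole [(R)-t-BuPyOx, 12 mol%], NH4PF6 (30 mol%), 12 (3 equiv), H2O (10 equiv), ClCH2CH2Cl–THF (5:1), 50 °C; MeOH–H2O work-up
Reagents that add atoms: none
Why: Transmetalation of 12 to the cationic palladium–PyOx complex gives a phenyl–palladium species that adds across C2=C3 of the chromone with phenyl to C2 (enantio-determining carbopalladation), and the palladium enolate is protonated by water faster than it can undergo β-hydride elimination to the flavone. The closest known reaction is the Pd(OCOCF3)2/t-BuPyOx-catalysed conjugate addition of arylboronic acids to chromones, which gives 2-arylchroman-4-ones. No ring is closed; ring C is only saturated at C2–C3. The single new stereocentre C2 is set by the ligand: the tert-butyl group of the oxazoline clashes with the carbonyl side of the chromone in one of the two insertion geometries, so phenyl is delivered to one face of C2, taken here to give (2S) with the (R)-ligand. The step needs face selectivity, conjugate addition rather than oxidative arylation, and tolerance of five phenols; C2 is the only acceptor carbon, the C5 hydroxyl activates C4=O by hydrogen bonding, and the medium is weakly acidic and free of base, so the 5-hydroxyflavanone cannot reopen to the chalcone and the new centre should not be eroded.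

**Compound list**
1 | 4-hydroxy-2,6-dimethoxybenzaldehyde | O=Cc1c(OC)cc(O)cc1OC | starting material
2 | 2-methoxyphenylmagnesium bromide | COc1ccccc1[Mg]Br | starting material
3 | (4-hydroxy-2,6-dimethoxyphenyl)(2-methoxyphenyl)methanol (racemic) | COc1ccccc1C(O)c1c(OC)cc(O)cc1OC | intermediate
4 | 4-(2-methoxybenzyl)-3,5-dimethoxyphenol | COc1ccccc1Cc1c(OC)cc(O)cc1OC | intermediate
5 | difluoroboron chelate of 6 (B bridging the phenol oxygen and the acetyl oxygen) | CC1=[O+][B-](F)(F)Oc2cc(OC)c(Cc3ccccc3OC)c(OC)c12 | intermediate
6 | 1-[6-hydroxy-2,4-dimethoxy-3-(2-methoxybenzyl)phenyl]ethanone | CC(=O)c1c(O)cc(OC)c(Cc2ccccc2OC)c1OC | intermediate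
7 | (E)-3-(dimethylamino)-1-[6-hydroxy-2,4-dimethoxy-3-(2-methoxybenzyl)phenyl]prop-2-en-1-one | CN(C)/C=C/C(=O)c1c(O)cc(OC)c(Cc2ccccc2OC)c1OC | intermediate
8 | 5,7-dimethoxy-6-(2-methoxybenzyl)-4H-chromen-4-one | COc1ccccc1Cc1c(OC)cc2occc(=O)c2c1OC | intermediate
9 | 5,7-dihydroxy-6-(2-hydroxybenzyl)-4H-chromen-4-one | Oc1ccccc1Cc1c(O)cc2occc(=O)c2c1O | intermediate
10 | phenol | Oc1ccccc1 | starting material
11 | methyl 5-formyl-2-hydroxybenzoate | COC(=O)c1cc(C=O)ccc1O | starting material
12 | phenylboronic acid | OB(O)c1ccccc1 | starting material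
13 | methyl 2-hydroxy-5-(2-phenyl-4H-1,3,2-benzodioxaborinin-4-yl)benzoate (racemic) | COC(=O)c1cc(ccc1O)C1OB(c2ccccc2)Oc2ccccc12 | intermediate
14 | methyl 2-hydroxy-5-(2-hydroxybenzyl)benzoate | COC(=O)c1cc(Cc2ccccc2O)ccc1O | intermediate
15 | 4-(2-hydroxybenzyl)-2-(hydroxymethyl)phenol | OCc1cc(Cc2ccccc2O)ccc1O | intermediate
16 | 5,7-dihydroxy-6-(2-hydroxybenzyl)-8-[2-hydroxy-5-(2-hydroxybenzyl)benzyl]-4H-chromen-4-one | O=c1ccoc2c(Cc3cc(Cc4ccccc4O)ccc3O)c(O)c(Cc3ccccc3O)c(O)c12 | intermediate
17 | isouvarinol, (2S)-5,7-dihydroxy-6-(2-hydroxybenzyl)-8-[2-hydroxy-5-(2-hydroxybenzyl)benzyl]-2-phenylchroman-4-one | O=C1C[C@@H](c2ccccc2)Oc2c(Cc3cc(Cc4ccccc4O)ccc3O)c(O)c(Cc3ccccc3O)c(O)c21 | target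

**Count and risks**
Total steps: 8. Longest linear sequence: 6 (steps 1, 2, 3, 4, 7, 8); steps 5 and 6 make the second fragment.

Steps most likely to fail:

Step 8. What may go wrong: the five free phenols, above all the C5-hydroxyl/C4-carbonyl chelating site, may sequester or reduce the cationic palladium catalyst, so that turnover stalls or an unselective background addition lowers the face selectivity. Fallback: set out from 16. Ac2O, pyridine and catalytic 4-(dimethylamino)pyridine should give the pentaacetate F1, an acyloxychromone with no free phenol. The same Pd(OCOCF3)2/(R)-t-BuPyOx addition of 12 should then give the (2S)-flavanone pentaacetate F2. Acid-catalysed methanolysis (HCl in MeOH, 25 °C), which cannot open ring C, would come back to the route at 17.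

Step 7. What may go wrong: self-condensation of the o-quinone methide with the phenol rings of 15, or over-benzylation of the monophenol rings of the product, may outrun attack by C8. Fallback: replace the free o-quinone methide by delivery through boron, setting out from 15 and 9. MnO2 (EtOAc, 25 °C) should oxidise the benzylic alcohol of 15 to 2-hydroxy-5-(2-hydroxybenzyl)benzaldehyde F3. Heating F3 with 9 and 12 (EtCO2H cat., toluene–dioxane, water removal) should let boron bridge O7 and the aldehyde oxygen, so that the C–C bond can only form at C8, giving the fused benzodioxaborin F4. Et3SiH/CF3CO2H reduction, as in step 5, would come back at 16.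

Step 5. What may go wrong: ortho-delivery to an aldehyde deactivated by its para-hydroxyl may be slow, and on prolonged heating a second phenol may add to the benzylic position (triarylmethane formation). Fallback: fix the aryl–CH2 bond with a carbon nucleophile instead, setting out from 11 and 2. 2 (2.2 equiv, THF, −40 °C, the phenoxide-deactivated ester being spared) should give the carbinol F5. Et3SiH/CF3CO2H should then give methyl 2-hydroxy-5-(2-methoxybenzyl)benzoate F6. BBr3 (CH2Cl2, −78 → 0 °C) should cleave the aryl methyl ether and come back at 14.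

**Further compounds**
F1 | step 8 | pentaacetate of 16: 6-(2-acetoxybenzyl)-8-[2-acetoxy-5-(2-acetoxybenzyl)benzyl]-4-oxo-4H-chromene-5,7-diyl diacetate | O=c1ccoc2c(Cc3cc(Cc4ccccc4OC(C)=O)ccc3OC(C)=O)c(OC(C)=O)c(Cc3ccccc3OC(C)=O)c(OC(C)=O)c12
F2 | step 8 | (2S)-flavanone pentaacetate (pentaacetate of 17) | O=C1C[C@@H](c2ccccc2)Oc2c(Cc3cc(Cc4ccccc4OC(C)=O)ccc3OC(C)=O)c(OC(C)=O)c(Cc3ccccc3OC(C)=O)c(OC(C)=O)c21
F3 | step 7 | 2-hydroxy-5-(2-hydroxybenzyl)benzaldehyde | O=Cc1cc(Cc2ccccc2O)ccc1O
F4 | step 7 | 2-phenyl-1,3,2-dioxaborin fused at O7 and C8 of chromone 9, bearing the 2-hydroxy-5-(2-hydroxybenzyl)phenyl group on its sp3 carbon (racemic) | O=c1ccoc2c3C(c4cc(Cc5ccccc5O)ccc4O)OB(c4ccccc4)Oc3c(Cc3ccccc3O)c(O)c12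
F5 | step 5 | methyl 2-hydroxy-5-[hydroxy(2-methoxyphenyl)methyl]benzoate (racemic) | COC(=O)c1cc(C(O)c2ccccc2OC)ccc1O
F6 | step 5 | methyl 2-hydroxy-5-(2-methoxybenzyl)benzoate | COC(=O)c1cc(Cc2ccccc2OC)ccc1O
A1 | direct plan | (5S)-1,1-bis(methylsulfanyl)-5-phenyl-5-(trimethylsilyloxy)pent-1-en-3-one | CSC(SC)=CC(=O)C[C@H](O[Si](C)(C)C)c1ccccc1
A2 | direct plan | 3-[3-[2-hydroxy-5-(2-hydroxybenzyl)phenyl]propanoyl]chroman-2-one | O=C(CCc1cc(Cc2ccccc2O)ccc1O)C1Cc2ccccc2OC1=O
A3 | direct plan | 2-(trimethylsilyloxy)-3-[1-(trimethylsilyloxy)-3-[2-(trimethylsilyloxy)-5-[2-(trimethylsilyloxy)benzyl]phenyl]prop-1-enyl]-4H-chromene | C[Si](C)(C)OC1=C(C(O[Si](C)(C)C)=CCc2cc(Cc3ccccc3O[Si](C)(C)C)ccc2O[Si](C)(C)C)Cc2ccccc2O1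
A4 | direct plan | (2S)-6-(methylsulfanyl)-2-phenyl-2,3-dihydro-4H-pyran-4-one | CSC1=CC(=O)C[C@@H](c2ccccc2)O1
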